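## Retrosynthetic overview

1. Endgame: the C1 and C19 acetates and the free C6–OH come from orthogonal ethers. Ring D (C16–C13) comes from a 5-exo vinyl-radical cyclization of a C15 carbinol made from a C8 formyl group. Ring C (C9–C11, C8–C14) comes from a Diels–Alder addition of butadiene to a transient 8-formyl-8,9-unsaturated spirolactone.
2. The 7,20-spirolactone is derived from a temporary 20,6-γ-lactone: Michael addition of C10 to tert-butyl acrylate (C10–C9), reduction of C20, then relactonization onto C7.
3. Ring A comes from a catalytic enantioselective Diels–Alder reaction of a 3-(1-silyloxyvinyl)butenolide (diene C2=C1–C10=C5, tether C20(=O)–O–C6) with methacrolein (C3=C4, C18, C19). This forms C2–C3 and C4–C5.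
4. Enabling feature: in ring A the C1 oxygen is para to the quaternary C4 that carries C19, C4 is the neighbour of C5, and the oxygenated one-carbon arms C6 (on C5) and C20 (on C10) are cis on adjacent atoms. Tying them as a butenolide makes C10=C5, together with the C1 enol ether, a polarity-matched 2-oxy diene.
5. Ring order: temporary γ-lactone → ring A → spiro δ-lactone → ring C → ring D.

Key step: step 3

Remark on numbering: atom numbers are those of the ent-kaurane skeleton (ring A = C1–C5, C10; lactone = C10, C20, O, C7, C8, C9; ring C = C8, C9, C11–C14; ring D = C8, C14, C13, C16, C15). One-pot sequences count as one step.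

Remark on the catalyst: the (R)-oxazaborolidinium ion is assigned from the accepted pre-transition-state model for 2-substituted acroleins, which predicts diene attack on the Si face of C4 and hence (R)-C4.

## Route

Step 1
Reactants: 1 3-acetyloxolan-2-one (2-acetylbutyrolactone)
Product: 2 3-acetyl-3-chlorooxolan-2-one (racemic)
Conditions: SO2Cl2, CH2Cl2, 0 °C → rt
Reagents that add atoms: sulfuryl chloride, O=S(=O)(Cl)Cl
Why: Electrophilic α-chlorination of a 1,3-dicarbonyl compound at its only doubly activated carbon (future C10); the new stereocentre is racemic and is erased in step 2.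

Step 2
Reactants: 2 3-acetyl-3-chlorooxolan-2-one
Product: 4 3-[1-(triisopropylsilyloxy)ethenyl]furan-2(5H)-one, via chloro silyl enol ether 3 (not isolated)
Conditions: i-Pr3SiOSO2CF3 (1.05 equiv), Et3N, CH2Cl2, −78 → 0 °C; then 1,8-diazabicyclo[5.4.0]undec-7-ene (DBU), 0 °C; used at once
Reagents that add atoms: triisopropylsilyl triflate, CC(C)[Si](OS(=O)(=O)C(F)(F)F)(C(C)C)C(C)C
Why: Soft enolization with O-silylation of the methyl ketone (only C2 can enolize because C10 is quaternary) followed by E2 dehydrochlorination should give the cross-conjugated 2-silyloxy diene, and silylating before the butenolide exists avoids 2-silyloxyfuran formation.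

Step 3
Reactants: 4 3-[1-(triisopropylsilyloxy)ethenyl]furan-2(5H)-one; 5 methacrolein
Product: 7 (3aR,4R)-4-(hydroxymethyl)-4-methyl-7-(triisopropylsilyloxy)-3a,4,5,6-tetrahydro-2-benzofuran-1(3H)-one, via Diels–Alder aldehyde 6 (not isolated)
Conditions: (R)-3,3-diphenyl-1-(2-methylphenyl)tetrahydro-1H,3H-pyrrolo[1,2-c][1,3,2]oxazaborole (20 mol %), HN(SO2CF3)2 (18 mol %), CH2Cl2, −78 → −40 °C; then MeOH, NaBH4, −78 → 0 °C
Reagents that add atoms: none
Why: This is a Diels–Alder reaction under chiral Lewis acid catalysis, the closest precedent being oxazaborolidinium-catalysed cycloadditions of 2-substituted acroleins with 2-silyloxy-1,3-dienes; the boron-bound s-trans methacrolein is attacked at C3 by the nucleophilic enol-ether terminus C2 while C4 closes onto C5, the β-carbon of the butenolide, in one concerted but asynchronous [4+2] event. Ring A is closed by this intermolecular suprafacial (4+2) union of the C2=C1–C10=C5 diene with the C3=C4 dienophile, and the γ-lactone that is already present becomes fused to it. The quaternary C4 is set by the catalyst, which shields one enantioface of the coordinated enal so that C5 bonds to the Si face of C4, and C5 follows from the endo position of the formyl group, which with the ring-locked geometry of C10=C5 (C6 on the outside of the diene) places C19 and C6 cis. Regiochemistry (C2–C3 and C4–C5, not the reverse) is secured twice, by the 2-silyloxy group and by the butenolide carbonyl that makes C5 the acceptor terminus. The step therefore needs regio-, endo- and enantioface control, and the in situ borohydride reduction only converts the sensitive neopentyl aldehyde into the alcohol, leaving the vinylogous silyl carbonate untouched.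

Step 4
Reactants: 7 C19 alcohol
Product: 8 C19 2-naphthylmethyl ether of 7
Conditions: NaH, 2-(bromomethyl)naphthalene, Bu4NI (cat.), THF/DMF, 0 °C → rt
Reagents that add atoms: 2-(bromomethyl)naphthalene, BrCc1ccc2ccccc2c1
Why: Williamson etherification of the neopentyl alkoxide; the lactone carbonyl is deactivated as a vinylogous silyl carbonate and C10 is still sp2, so translactonization onto C19 should not compete.

Step 5
Reactants: 8 C19 2-naphthylmethyl ether; 9 tert-butyl acrylate
Product: 11 tert-butyl 3-(C10)-propanoate with C1–OH cis to C20 and the 20,6-γ-lactone cis-fused, via C1 ketone 10 (not isolated)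
Conditions: Bu4NF·3H2O (1.05 equiv), THF, −40 → 0 °C; then MeOH, NaBH4, −40 → 0 °C
Reagents that add atoms: none
Why: Fluoride unmasks the β-keto lactone enolate, whose Michael addition to the acrylate should occur on the face opposite the axial C19 arm (the only face that keeps the γ-lactone cis-fused, so C9 ends trans to C6 and C20 cis to C6), and the C1 ketone is then reduced by axial hydride delivery anti to the axial C20 carbonyl to give the equatorial C1 alcohol cis to C20.

Step 6
Reactants: 11 C1 alcohol
Product: 12 C1,C19-bis(2-naphthylmethyl) ether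
Conditions: 2-naphthylmethyl 2,2,2-trichloroacetimidate, CF3SO3H (cat.), CH2Cl2, −20 °C
Reagents that add atoms: 2-naphthylmethyl 2,2,2-trichloroacetimidate, N=C(OCc1ccc2ccccc2c1)C(Cl)(Cl)Cl
Why: Acid-catalysed trichloroacetimidate etherification protects the hindered C1 hydroxyl without forming an alkoxide that could lactonize onto C7 or undergo retro-aldol cleavage.

Step 7
Reactants: 12 bis(2-naphthylmethyl) ether
Product: 14 7,20-spirolactone bearing free C6–OH, via seco diol ester 13 (not isolated)
Conditions: LiBH4, THF, 0 °C → rt; aqueous work-up; then p-toluenesulfonic acid monohydrate (cat.), toluene, 60 °C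
Reagents that add atoms: none
Why: Chemoselective hydride reduction of the γ-lactone (the tert-butyl ester and the ethers should survive) gives the C6/C20 diol, and acid-catalysed transesterification then closes the six-membered 7,20-lactone in preference to the seven-membered ring through C6–OH.

Step 8
Reactants: 14 spirolactone alcohol
Product: 15 C6 tert-butyldiphenylsilyl ether
Conditions: t-BuPh2SiCl, imidazole, DMF, rt
Reagents that add atoms: tert-butyl(chloro)diphenylsilane, CC(C)(C)[Si](Cl)(c1ccccc1)c1ccccc1
Why: Silylation of the only free hydroxyl; the bulky silyl group also adds shielding on the C5 side of the lactone for step 11.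

Step 9
Reactants: 15 silyl ether
Product: 16 C8-formyl spirolactone (enolized, C8 epimers)
Conditions: LiN(SiMe3)2 (2.2 equiv), THF, −78 °C; HCO2CH2CF3; then 1 M HCl
Reagents that add atoms: 2,2,2-trifluoroethyl formate, O=COCC(F)(F)F
Why: Claisen-type C-formylation of the lactone enolate at C8, the only α-position that carries hydrogen.

Step 10
Reactants: 16 formyl lactone
Product: 17 C8-formyl C8-phenylselanyl spirolactone (C8 epimers)
Conditions: PhSeCl, pyridine, CH2Cl2, 0 °C
Reagents that add atoms: benzeneselenenyl chloride, Cl[Se]c1ccccc1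
Why: Electrophilic selenenylation of the enolized 1,3-dicarbonyl unit at C8.

Step 11
Reactants: 17 selenide; 18 buta-1,3-diene
Product: 21 tricyclic aldehyde with cis-fused cyclohex-12-ene ring C and quaternary C8–CHO, via selenoxide 19 (not isolated), via formyl dienophile 20 (not isolated)
Conditions: 3-chloroperbenzoic acid, CH2Cl2, −78 °C; then buta-1,3-diene (excess), ZnCl2 (20 mol %), −78 → 20 °C, sealed vessel
Reagents that add atoms: none
Why: Selenoxide syn-elimination (only C9 carries β-hydrogen) unveils a doubly activated 2-formyl enoate dienophile, and the Diels–Alder addition of butadiene should occur suprafacially on the lactone face flanked by C1, away from C5 with its silyloxymethyl group and the axial C19 arm, which fixes C9 and the quaternary C8 (C11 and C14 cis, formyl cis to H9).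

Step 12
Reactants: 21 tricyclic aldehyde
Product: 22 C15 carbinol bearing the 1-bromovinyl group (C15 epimers)
Conditions: vinyl bromide, LiN(i-Pr)2, THF/Et2O/pentane, −110 °C; then 21; aq. NH4Cl
Reagents that add atoms: 1-bromovinyllithium (from vinyl bromide), [Li]C(Br)=C
Why: Carbonyl 1,2-addition of the α-bromovinyl carbenoid to the non-enolizable aldehyde, which should be far faster than attack on the lactone at this temperature; the C15 configuration is irrelevant because it is oxidized in step 14.

Step 13
Reactants: 22 bromovinyl carbinol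
Product: 23 tetracyclic 15-hydroxy-16-methylene compound (C15 epimers)
Conditions: Bu3SnH (high concentration), azobis(isobutyronitrile) (cat.), benzene, 80 °C
Reagents that add atoms: none
Why: Tin-hydride-mediated vinyl radical cyclization, 5-exo-trig onto C13 of the ring C alkene, closes ring D as a bicyclo[3.2.1]octane; C13 is fixed by the geometric demand of the two-carbon bridge from C8, and fast hydrogen transfer traps the kinetic radical at C12.

Step 14
Reactants: 23 allylic alcohol
Product: 24 15-oxo-16-methylene enone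
Conditions: Dess–Martin periodinane, CH2Cl2, rt
Reagents that add atoms: none
Why: Hypervalent iodine oxidation of the secondary allylic alcohol to the α-methylene cyclopentanone.

Step 15
Reactants: 24 enone
Product: 25 C1,C19-diol
Conditions: 2,3-dichloro-5,6-dicyano-1,4-benzoquinone (DDQ), CH2Cl2/pH 7 buffer, rt
Reagents that add atoms: none
Why: Oxidative cleavage of the electron-rich 2-naphthylmethyl ethers (hydride abstraction, then hydrolysis of the oxocarbenium ion) should leave the enone, the lactone and the silyl ether intact.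

Step 16
Reactants: 25 diol
Product: 26 C1,C19-diacetate
Conditions: Ac2O, pyridine, 4-(dimethylamino)pyridine (cat.), CH2Cl2, 0 °C → rt, directly after step 15
Reagents that add atoms: acetic anhydride, CC(=O)OC(C)=O
Why: Nucleophile-catalysed acetylation of both free hydroxyls; prompt acylation of C1–OH prevents lactone migration from C20 to C1.

Step 17
Reactants: 26 diacetate
Product: 27 target compound
Conditions: HF·pyridine, THF/pyridine, 0 °C → rt
Reagents that add atoms: none
Why: Fluoride-mediated desilylation under buffered acidic conditions should free C6–OH without acetyl migration or addition to the enone.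

## Compound list

1 | 3-acetyloxolan-2-one (2-acetylbutyrolactone, racemic) | CC(=O)C1CCOC1=O | starting material
2 | 3-acetyl-3-chlorooxolan-2-one (racemic) | CC(=O)C1(Cl)CCOC1=O | intermediate
3 | 3-chloro-3-[1-(triisopropylsilyloxy)ethenyl]oxolan-2-one (racemic) | C=C(O[Si](C(C)C)(C(C)C)C(C)C)C1(Cl)CCOC1=O | intermediate
4 | 3-[1-(triisopropylsilyloxy)ethenyl]furan-2(5H)-one | C=C(O[Si](C(C)C)(C(C)C)C(C)C)C1=CCOC1=O | intermediate
5 | methacrolein (2-methylprop-2-enal) | C=C(C)C=O | starting material
6 | (3aR,4R)-4-methyl-1-oxo-7-(triisopropylsilyloxy)-1,3,3a,4,5,6-hexahydro-2-benzofuran-4-carbaldehyde (C19 formyl cis to C6) | CC(C)[Si](OC1=C2C(=O)OC[C@@H]2[C@](C)(C=O)CC1)(C(C)C)C(C)C | intermediate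
7 | (3aR,4R)-4-(hydroxymethyl)-4-methyl-7-(triisopropylsilyloxy)-3a,4,5,6-tetrahydro-2-benzofuran-1(3H)-one | CC(C)[Si](OC1=C2C(=O)OC[C@@H]2[C@](C)(CO)CC1)(C(C)C)C(C)C | intermediate
8 | C19 2-naphthylmethyl ether of 7 | CC(C)[Si](OC1=C2C(=O)OC[C@@H]2[C@](C)(COCc3ccc4ccccc4c3)CC1)(C(C)C)C(C)C | intermediate
9 | tert-butyl acrylate | C=CC(=O)OC(C)(C)C | starting material
10 | ring A C1 ketone with quaternary C10 (propanoate arm trans to C6, 20,6-γ-lactone cis-fused, C19 naphthylmethyl ether) | CC(C)(C)OC(=O)CC[C@@]12C(=O)OC[C@@H]1[C@](C)(COCc3ccc4ccccc4c3)CCC2=O | intermediate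
11 | C1 alcohol of 10 (C1–OH cis to C20) | CC(C)(C)OC(=O)CC[C@@]12C(=O)OC[C@@H]1[C@](C)(COCc3ccc4ccccc4c3)CC[C@@H]2O | intermediate
12 | C1,C19-bis(2-naphthylmethyl) ether of 11 | CC(C)(C)OC(=O)CC[C@@]12C(=O)OC[C@@H]1[C@](C)(COCc3ccc4ccccc4c3)CC[C@@H]2OCc5ccc6ccccc6c5 | intermediate
13 | C6,C20-diol tert-butyl ester (γ-lactone reduced) | CC(C)(C)OC(=O)CC[C@]1(CO)[C@@H](OCc5ccc6ccccc6c5)CC[C@@](C)(COCc3ccc4ccccc4c3)[C@H]1CO | intermediate
14 | 7,20-spirolactone with free C6–OH | O=C1CC[C@]2(CO1)[C@@H](OCc5ccc6ccccc6c5)CC[C@@](C)(COCc3ccc4ccccc4c3)[C@H]2CO | intermediate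
15 | C6 tert-butyldiphenylsilyl ether of 14 | O=C1CC[C@]2(CO1)[C@@H](OCc5ccc6ccccc6c5)CC[C@@](C)(COCc3ccc4ccccc4c3)[C@H]2CO[Si](c7ccccc7)(c8ccccc8)C(C)(C)C | intermediate
16 | C8-formyl spirolactone (C8 epimers, enolized) | O=CC1C[C@]2(COC1=O)[C@@H](OCc5ccc6ccccc6c5)CC[C@@](C)(COCc3ccc4ccccc4c3)[C@H]2CO[Si](c7ccccc7)(c8ccccc8)C(C)(C)C | intermediate
17 | C8-formyl C8-phenylselanyl spirolactone (C8 epimers) | O=CC1([Se]c9ccccc9)C[C@]2(COC1=O)[C@@H](OCc5ccc6ccccc6c5)CC[C@@](C)(COCc3ccc4ccccc4c3)[C@H]2CO[Si](c7ccccc7)(c8ccccc8)C(C)(C)C | intermediate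
18 | buta-1,3-diene | C=CC=C | starting material
19 | selenoxide of 17 | O=CC1([Se](=O)c9ccccc9)C[C@]2(COC1=O)[C@@H](OCc5ccc6ccccc6c5)CC[C@@](C)(COCc3ccc4ccccc4c3)[C@H]2CO[Si](c7ccccc7)(c8ccccc8)C(C)(C)C | intermediate
20 | 8-formyl-8,9-unsaturated spirolactone | O=CC1=C[C@]2(COC1=O)[C@@H](OCc5ccc6ccccc6c5)CC[C@@](C)(COCc3ccc4ccccc4c3)[C@H]2CO[Si](c7ccccc7)(c8ccccc8)C(C)(C)C | intermediate
21 | tricyclic aldehyde (ring C cyclohex-12-ene cis-fused to the lactone, C8 quaternary with CHO cis to H9) | O=C[C@]12CC=CC[C@H]1[C@]1(COC2=O)[C@@H](OCc5ccc6ccccc6c5)CC[C@@](C)(COCc3ccc4ccccc4c3)[C@H]1CO[Si](c7ccccc7)(c8ccccc8)C(C)(C)C | intermediate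
22 | C15 (1-bromovinyl)carbinol (C15 epimers) | C=C(Br)C(O)[C@]12CC=CC[C@H]1[C@]1(COC2=O)[C@@H](OCc5ccc6ccccc6c5)CC[C@@](C)(COCc3ccc4ccccc4c3)[C@H]1CO[Si](c7ccccc7)(c8ccccc8)C(C)(C)C | intermediate
23 | tetracyclic 15-hydroxy-16-methylene compound (C15 epimers) | C=C1C(O)[C@]23C[C@H]1CC[C@H]2[C@]1(COC3=O)[C@@H](OCc5ccc6ccccc6c5)CC[C@@](C)(COCc3ccc4ccccc4c3)[C@H]1CO[Si](c7ccccc7)(c8ccccc8)C(C)(C)C | intermediate
24 | 15-oxo-16-methylene enone, C1/C19 naphthylmethyl ethers, C6 silyl ether | C=C1C(=O)[C@]23C[C@H]1CC[C@H]2[C@]1(COC3=O)[C@@H](OCc5ccc6ccccc6c5)CC[C@@](C)(COCc3ccc4ccccc4c3)[C@H]1CO[Si](c7ccccc7)(c8ccccc8)C(C)(C)C | intermediate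
25 | C1,C19-diol, C6 silyl ether | C=C1C(=O)[C@]23C[C@H]1CC[C@H]2[C@]1(COC3=O)[C@@H](O)CC[C@@](C)(CO)[C@H]1CO[Si](c7ccccc7)(c8ccccc8)C(C)(C)C | intermediate
26 | C1,C19-diacetate, C6 silyl ether | C=C1C(=O)[C@]23C[C@H]1CC[C@H]2[C@]1(COC3=O)[C@@H](OC(C)=O)CC[C@@](C)(COC(C)=O)[C@H]1CO[Si](c7ccccc7)(c8ccccc8)C(C)(C)C | intermediate
27 | target: 1,19-diacetoxy-6-hydroxy-15-oxo-6,7-seco-ent-kaur-16-en-7,20-olide | C=C1C(=O)[C@]23C[C@H]1CC[C@H]2[C@]1(COC3=O)[C@@H](OC(C)=O)CC[C@@](C)(COC(C)=O)[C@H]1CO | target

## Step count and risks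

Total step count: 17. Longest linear sequence: 17 steps (from 1).

The three steps most likely to fail:

**Step 3.** The chiral Lewis acid may discriminate the enantiofaces of methacrolein poorly with this unusually substituted diene, or acid-induced desilylation of the diene may outrun the cycloaddition. Fallback: setting out from 4 and 5, the cycloaddition is promoted by the achiral Lewis acid Me2AlCl (CH2Cl2, −78 °C), which should keep the regiochemical and endo preferences, and the same NaBH4 quench is applied. This should give the racemate, that is aldehyde 6 together with the enantiomeric aldehyde F1 and, after reduction, alcohol 7 together with the enantiomeric alcohol F2. Resolution by preparative chromatography on a chiral stationary phase delivers 7, where the route is rejoined.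

**Step 11.** The transient formyl dienophile may be consumed by hydration or hetero-Diels–Alder self-condensation before butadiene adds at the neopentylic C9. Fallback, which avoids the formyl dienophile and builds ring C by conjugate addition, enolate chemistry and metathesis:
- Setting out from 15, selenenylation of the lactone enolate (LiN(i-Pr)2, PhSeBr) gives the C8 phenylselanyl lactone F3, and oxidation with H2O2 followed by syn-elimination gives the 8,9-unsaturated spirolactone F4.
- Conjugate allylation (allylmagnesium bromide, CuBr·SMe2, Me3SiCl, THF, −78 °C) should add C11–C13 to C9 from the C1 side to give the C9-allyl lactone F5.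
- The enolate of F5 is allylated at C8 (LiN(i-Pr)2, allyl bromide) to the 8,9-diallyl lactone F6, obtained as C8 epimers.
- A second enolization with C-formylation (LiN(SiMe3)2, 2,2,2-trifluoroethyl formate) should bring in C15 anti to the C9 allyl group, giving the C8-formyl 8,9-diallyl lactone F7.
- Ring-closing metathesis with second-generation Grubbs catalyst closes ring C and rejoins the route at 21.

**Step 13.** The vinyl radical may be reduced before it cyclizes, or the cyclized radical may undergo homoallyl rearrangement to the bicyclo[2.2.2]octane skeleton. Fallback: setting out from 21, ethynylmagnesium bromide (THF, −78 °C) adds to the aldehyde to give the C15 propargylic alcohol F8. A palladium-catalysed reductive enyne cyclization (Pd2(dba)3, tri(o-tolyl)phosphine, acetic acid, polymethylhydrosiloxane, toluene) then closes the C16–C13 bond by hydropalladation of the alkyne, 5-exo carbopalladation of the ring C alkene and hydride capture. The route is rejoined at 23.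

## Further compounds

F1 | step 3 | enantiomer of aldehyde 6 | CC(C)[Si](OC1=C2C(=O)OC[C@H]2[C@@](C)(C=O)CC1)(C(C)C)C(C)C
F2 | step 3 | enantiomer of alcohol 7 | CC(C)[Si](OC1=C2C(=O)OC[C@H]2[C@@](C)(CO)CC1)(C(C)C)C(C)C
F3 | step 11 | C8 phenylselanyl lactone (C8 epimers) | O=C1C([Se]c9ccccc9)C[C@]2(CO1)[C@@H](OCc5ccc6ccccc6c5)CC[C@@](C)(COCc3ccc4ccccc4c3)[C@H]2CO[Si](c7ccccc7)(c8ccccc8)C(C)(C)C
F4 | step 11 | 8,9-unsaturated spirolactone | O=C1C=C[C@]2(CO1)[C@@H](OCc5ccc6ccccc6c5)CC[C@@](C)(COCc3ccc4ccccc4c3)[C@H]2CO[Si](c7ccccc7)(c8ccccc8)C(C)(C)C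
F5 | step 11 | C9-allyl lactone | O=C1C[C@@H](CC=C)[C@]2(CO1)[C@@H](OCc5ccc6ccccc6c5)CC[C@@](C)(COCc3ccc4ccccc4c3)[C@H]2CO[Si](c7ccccc7)(c8ccccc8)C(C)(C)C
F6 | step 11 | 8,9-diallyl lactone (C8 epimers) | O=C1C(CC=C)[C@@H](CC=C)[C@]2(CO1)[C@@H](OCc5ccc6ccccc6c5)CC[C@@](C)(COCc3ccc4ccccc4c3)[C@H]2CO[Si](c7ccccc7)(c8ccccc8)C(C)(C)C
F7 | step 11 | C8-formyl 8,9-diallyl lactone | O=C[C@]1(CC=C)[C@@H](CC=C)[C@]2(COC1=O)[C@@H](OCc5ccc6ccccc6c5)CC[C@@](C)(COCc3ccc4ccccc4c3)[C@H]2CO[Si](c7ccccc7)(c8ccccc8)C(C)(C)C
F8 | step 13 | C15 propargylic alcohol (C15 epimers) | C#CC(O)[C@]12CC=CC[C@H]1[C@]1(COC2=O)[C@@H](OCc5ccc6ccccc6c5)CC[C@@](C)(COCc3ccc4ccccc4c3)[C@H]1CO[Si](c7ccccc7)(c8ccccc8)C(C)(C)C
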